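## Structural features

The target **25** is a C25 sesterterpenoid: a bicyclic octalin (labdane-type numbering; ring A = C1–C5 and C10, ring B = C5–C10) carries on C9 a chain C11–C16 that ends at the β-carbon of a furan-2(5H)-one. Ring A is saturated and holds the gem-dimethyl carbon C4. Ring B holds the only ring double bond, the tetrasubstituted C8=C9 (methyl on C8, chain on C9), directly next to the quaternary ring-fusion carbon C10. There are only two stereocentres and they are adjacent: C5 (R, bearing H) and C10 (S, bearing CH3). The SMILES places H-5 and the C10 methyl on the same face, so the rings are cis-fused, the C5 epimer of the usual trans labdane bicycle. The chain has a saturated C11–C12 link, a trisubstituted C13=C14 bond (E; the hydroxymethyl group on C13 is trans to C15, so C12 and C15 are cis) and an E C15=C16 bond, all conjugated with the lactone C=C. Fragile parts are the cross-conjugated trienyl butenolide (base, nucleophiles, light), the primary allylic alcohol (ionisation) and C8=C9 (acid-induced migration). The real difficulty is C10, a quaternary stereocentre with no heteroatom handle, placed between the fully substituted C9 and the neopentyl C5 and cis to H-5; neither chair-type cyclisation of an all-E polyene nor the trans-fused chiral-pool labdanes give this. The key step exploits the C9–C10 bond: an sp2 carbon of a tetrasubstituted ring-B olefin bound to a quaternary carbon whose neighbour C5 carries the other ring-B arm (C6) on the same face of ring A.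

## Logic of the disconnections

**25 ⇒ 23 + 24.** The C16–C17 bond (chain to butenolide β-carbon) is cut. This brings the base- and light-sensitive lactone in last, under neutral conditions, and removes it from every earlier step. Both chain olefins are already fixed in **23**, so the forward coupling must be stereoretentive at both sp2 carbons and must tolerate the free allylic alcohol.

**23 ⇒ 22 ⇒ 18 + 20 (through 21).** The hydroxymethyl group is taken back to an ester (**22**) and the C13=C14 bond is cut by carbonyl olefination. The ester serves both as activating group and as the latent CH2OH; **20** supplies C14–C16 with the E C15=C16 bond and the tin handle in place. The forward step must be E-selective at C13=C14 and leave the C–Sn bond intact. **20** comes from commercial **19** by oxidation.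

**18 ⇒ 15 + 16 (through 17); 15 ⇒ 14.** The sp3–sp3 bond C12–C13 is cut; forward it is the alkylation of a stabilised carbanion by a primary iodide made from alcohol **14**. This leaves a bicyclic C16 alcohol that carries only C11–C12. The demand is substitution without elimination toward C11.

**14 ⇒ 13.** No bond is cut; a C1=C2 double bond is added retrosynthetically in ring A. It is the footprint of the key step. Forward, this disubstituted olefin must be saturated in the presence of the tetrasubstituted C8=C9.

**13 ⇒ 12 (key disconnection).** The C9–C10 bond is cut, opening ring B. In one sentence: ring B, the quaternary stereocentre C10 and the cis ring fusion are made by an intramolecular Heck cyclisation of the alkenyl iodide **12** onto the ring-A olefin. The cut is made here because a quaternary carbon attached to an sp2 carbon is the retron of this reaction, and because a syn carbopalladation delivered from a tether on C5 can only give the cis fusion. The gain is large: a bicycle with two adjacent stereocentres and a tetrasubstituted olefin goes back to a monocycle with one stereocentre. The demand is an alkenyl iodide with iodine cis to C7 (Z) and exo ring closure.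

**12 ⇒ 7 + 8 (through 9, 10, 11).** The C7–C8 and C9–I bonds are cut. Forward, a syn carbometalation of the alkyne of **8** sets the tetrasubstituted olefin geometry by mechanism and brings in the C8 methyl, C9, C11, C12 and the C12 oxygen in one commercial piece. The demand is delivery of the alkyl group to the alkyne carbon remote from oxygen, syn addition, and halogenation with retention.

**7 ⇒ 6 ⇒ 5 ⇒ 2 + 3 (through 4); 2 ⇒ 1.** The C5–C6 bond is cut by a [3,3] retron. Forward, the shift transfers the carbinol chirality of **2** to C5 and moves the ring olefin to C10=C1, where the key step needs it. **2** comes from the achiral, commercial enone **1** by enantioselective reduction, so one catalytic asymmetric step is the source of all chirality. The demand is clean suprafacial transfer at a hindered terminus.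

## Other disconnections considered

**Alternative 1:** This is the plan that comes to mind first for an angular-methyl decalin. The side chain is cut at C9–C11 and the bicycle is taken from the Wieland–Miescher ketone **A1** through the 4,4-dimethyl-Δ5-octalone **A2**. The forward key step would be hydrogenation of the C5=C6 bond of **A2** to set C5, followed by methylation and enol triflate coupling at C8/C9. The chosen plan is preferred because hydrogen is expected to reach C5=C6 from the face opposite the angular methyl group, which leads to the trans fusion. The one stereocentre that makes this target unusual is therefore the one this sequence is likely to set wrongly. In addition, a C3 carbonyl has to be removed, and the gem-dimethyl group, the C8 methyl and the C9 substituent have to be added one at a time.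

**Alternative 2:** Both rings are cut at once (C4–C5 and C9–C10) to the acyclic (6Z)-β-keto ester **A3**. The forward key step would be a Stork–Eschenmoser-type cationic bicyclisation of **A3**, in which the Z central olefin is translated into the cis fusion of the bicyclic β-keto ester **A4** (the biomimetic route). It is attractive, but the chosen plan is preferred on three grounds. First, absolute configuration would rest either on a chiral acid not yet shown for this terminator and olefin geometry, or on an oxygen stereocontroller at C3 that must be excised later. Second, with a Z olefin the second ring closure is slower, so a longer-lived monocyclic cation can leak to the trans isomer. Third, C11 emerges as an ester, so the C8 methyl and C12 both need extra steps.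

**Alternative 3:** Ring B is a cyclohexene with its double bond next to the ring fusion, the retron of an intramolecular Diels–Alder reaction. Cutting C5–C10 and C6–C7 gives the achiral triene **A5**, and the forward key step would be its thermal cycloaddition. The chosen plan is preferred because the diene terminus C10 of **A5** is fully substituted, so the s-cis conformer suffers 1,3-allylic strain and the unactivated dienophile would need forcing temperatures. Endo and exo modes would give a cis/trans mixture. **A5** also contains no element that could control absolute configuration.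

Key step: step 6

Remark (reading of the target): the SMILES is taken as drawn, with H-5 and CH3-10 cis (5R,10S), 13E (C12 cis to C15) and 15E.

Remark (numbering): short-lived species of catalytic cycles are described in the Why lines and carry no compound numbers; stoichiometric intermediates made in the flask are numbered.

## Route

Step 1
Reactants: 1 2,4,4-trimethylcyclohex-2-en-1-one
Product: 2 (1S)-2,4,4-trimethylcyclohex-2-en-1-ol
Conditions: (R)-2-methyl-CBS-oxazaborolidine (10 mol%), BH3·SMe2 (0.7 equiv), THF, −20 °C; MeOH
Reagents that add atoms: none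
Why: Corey–Bakshi–Shibata reduction of an α-substituted cyclic enone; with the alkenyl arm as the large group the (R)-catalyst should give the (S)-carbinol (the antipodal catalyst is available if the sense proves opposite), and this is the only stereocentre from which C5 and then C10 are derived.

Step 2
Reactants: 2 (1S)-2,4,4-trimethylcyclohex-2-en-1-ol; 3 triethyl orthoacetate
Product: 5 ethyl 2-[(1R)-2,6,6-trimethylcyclohex-2-en-1-yl]acetate, via ketene acetal 4 (not isolated)
Conditions: MeC(OEt)3 (6 equiv), EtCO2H (5 mol%), 140 °C, EtOH distilled off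
Reagents that add atoms: none
Why: Johnson–Claisen rearrangement; the [3,3] shift is suprafacial, so the new C5–C6 bond forms on the ring face that carried the C–O bond and the (S)-carbinol becomes (R)-C5, while the double bond moves to C10=C1.

Step 3
Reactants: 5 ethyl 2-[(1R)-2,6,6-trimethylcyclohex-2-en-1-yl]acetate
Product: 6 2-[(1R)-2,6,6-trimethylcyclohex-2-en-1-yl]ethan-1-ol
Conditions: LiAlH4, Et2O, 0 °C
Reagents that add atoms: none
Why: Hydride reduction of an ester to the primary alcohol; C5 is not α to the carbonyl and cannot epimerise.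

Step 4
Reactants: 6 2-[(1R)-2,6,6-trimethylcyclohex-2-en-1-yl]ethan-1-ol
Product: 7 (6R)-6-(2-bromoethyl)-1,5,5-trimethylcyclohex-1-ene
Conditions: CBr4, PPh3, CH2Cl2, 0 °C
Reagents that add atoms: carbon tetrabromide, BrC(Br)(Br)Br
Why: Appel reaction; neutral SN2 conversion of a primary alcohol that leaves the acid-sensitive ring olefin and C5 untouched.

Step 5
Reactants: 7 (6R)-6-(2-bromoethyl)-1,5,5-trimethylcyclohex-1-ene; 8 pent-3-yn-1-ol
Product: 12 (3Z)-3-iodo-4-methyl-6-[(1R)-2,6,6-trimethylcyclohex-2-en-1-yl]hex-3-en-1-ol, via Grignard reagent 9 (not isolated), via magnesium alkoxide 10 (not isolated), via alkenylmagnesium chelate 11 (not isolated)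
Conditions: 7, Mg, THF, rt; 8 (1.3 equiv), MeMgBr (1.0 equiv per 8), THF, 0 °C; combine, Fe(acac)3 (15 mol%), −78 → 0 °C; I2, −78 → 0 °C
Reagents that add atoms: iodine, [I][I]
Why: Iron-catalysed, alkoxide-directed syn-carbomagnesiation of a homopropargylic alcohol: the alkyl group of 9 goes to the alkyne carbon remote from oxygen (C8) and magnesium to C9 within a five-membered alkoxide chelate. Iodinolysis with retention leaves iodine cis to the new C7–C8 bond, the Z geometry that ring closure requires.

Step 6
Reactants: 12 (3Z)-3-iodo-4-methyl-6-[(1R)-2,6,6-trimethylcyclohex-2-en-1-yl]hex-3-en-1-ol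
Product: 13 2-[(4aR,8aS)-2,5,5,8a-tetramethyl-3,4,4a,5,6,8a-hexahydronaphthalen-1-yl]ethan-1-ol
Conditions: Pd(OAc)2 (10 mol%), PPh3 (30 mol%), Ag2CO3 (2 equiv), MeCN, 80 °C
Reagents that add atoms: none
Why: Intramolecular Mizoroki–Heck reaction of the type used to make quaternary carbons. Zerovalent palladium inserts into the C9–I bond of 12, Ag2CO3 removes iodide, and the cationic alkenylpalladium adds syn across the ring-A olefin C10=C1. Ring B closes in the 6-exo-trig mode (C9 to C10, palladium to C1); the 7-endo mode would need the larger ring and is not expected. The one new stereocentre, C10, is controlled by C5: the link C6–C7–C8=C9 can hold the C9–Pd bond coplanar with C10=C1 only over the olefin face on which the pseudoaxial C5–C6 bond stands, so C9 and C6 end up cis on ring A, which is the cis ring fusion (10S from 5R). The alkylpalladium at C1 has no hydrogen on C10 and must eliminate toward C2, so the quaternary centre cannot be lost and diene 13 results. The C8=C9 bond is carried in from 12 with the geometry that the ring needs and ends tetrasubstituted next to C10 without any later olefin-forming step. Selectivity needed is oxidative addition only at the alkenyl iodide (the free alcohol and the ring olefin are inert to it), exo over endo insertion (ring size) and one olefin face (tether). Ag2CO3 also suppresses re-addition of palladium hydride, and any migration of the C1=C2 bond that still occurs is harmless because step 7 saturates ring A.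

Step 7
Reactants: 13 2-[(4aR,8aS)-2,5,5,8a-tetramethyl-3,4,4a,5,6,8a-hexahydronaphthalen-1-yl]ethan-1-ol
Product: 14 2-[(4aR,8aS)-2,5,5,8a-tetramethyl-3,4,4a,5,6,7,8,8a-octahydronaphthalen-1-yl]ethan-1-ol
Conditions: H2 (3 atm), RhCl(PPh3)3 (5 mol%), benzene/EtOH, rt
Reagents that add atoms: none
Why: Homogeneous hydrogenation with RhCl(PPh3)3 should reduce the cis-disubstituted ring-A olefin and leave the tetrasubstituted C8=C9 bond untouched; positional isomers of the ring-A olefin converge on the same product and no stereocentre is formed.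

Step 8
Reactants: 14 2-[(4aR,8aS)-2,5,5,8a-tetramethyl-3,4,4a,5,6,7,8,8a-octahydronaphthalen-1-yl]ethan-1-ol
Product: 15 (4aR,8aS)-1-(2-iodoethyl)-2,5,5,8a-tetramethyl-3,4,4a,5,6,7,8,8a-octahydronaphthalene
Conditions: I2, PPh3, imidazole, CH2Cl2, 0 °C → rt
Reagents that add atoms: iodine, [I][I]
Why: Appel-type iodination of a primary alcohol under buffered conditions, which should not move the C8=C9 bond.

Step 9
Reactants: 15 (4aR,8aS)-1-(2-iodoethyl)-2,5,5,8a-tetramethyl-3,4,4a,5,6,7,8,8a-octahydronaphthalene; 16 triethyl phosphonoacetate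
Product: 18 ethyl 2-(diethoxyphosphoryl)-4-[(4aR,8aS)-2,5,5,8a-tetramethyl-3,4,4a,5,6,7,8,8a-octahydronaphthalen-1-yl]butanoate, via sodium phosphonoacetate 17 (not isolated)
Conditions: 16 (2.5 equiv), NaH (2.4 equiv), THF/DMF, 0 → 60 °C
Reagents that add atoms: none
Why: SN2 C-alkylation of a phosphonate-stabilised carbanion by a primary iodide forms C12–C13; the soft, weakly basic nucleophile disfavours elimination toward C11 and the excess of 16 limits dialkylation. The new centre at C13 (mixture of epimers) becomes sp2 in step 11.

Step 10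
Reactants: 19 (2E)-3-(tributylstannyl)prop-2-en-1-ol
Product: 20 (2E)-3-(tributylstannyl)prop-2-enal
Conditions: MnO2 (15 equiv), CH2Cl2, rt
Reagents that add atoms: none
Why: Allylic oxidation with MnO2; the E geometry and the C–Sn bond are retained.

Step 11
Reactants: 18 ethyl 2-(diethoxyphosphoryl)-4-[(4aR,8aS)-2,5,5,8a-tetramethyl-3,4,4a,5,6,7,8,8a-octahydronaphthalen-1-yl]butanoate; 20 (2E)-3-(tributylstannyl)prop-2-enal
Product: 22 ethyl (2E,4E)-2-{2-[(4aR,8aS)-2,5,5,8a-tetramethyl-3,4,4a,5,6,7,8,8a-octahydronaphthalen-1-yl]ethyl}-5-(tributylstannyl)penta-2,4-dienoate, via phosphonate carbanion 21 (not isolated)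
Conditions: NaH, THF, 0 °C; then 20, 0 °C → rt
Reagents that add atoms: none
Why: Horner–Wadsworth–Emmons olefination of an α-alkyl phosphonoacetate with an enal; reversible addition and the more stable anti oxaphosphetane should place the ester trans to C15 (E), that is C12 cis to C15 as in the target. C15=C16 comes unchanged from 20.

Step 12
Reactants: 22 ethyl (2E,4E)-2-{2-[(4aR,8aS)-2,5,5,8a-tetramethyl-3,4,4a,5,6,7,8,8a-octahydronaphthalen-1-yl]ethyl}-5-(tributylstannyl)penta-2,4-dienoate
Product: 23 (2E,4E)-2-{2-[(4aR,8aS)-2,5,5,8a-tetramethyl-3,4,4a,5,6,7,8,8a-octahydronaphthalen-1-yl]ethyl}-5-(tributylstannyl)penta-2,4-dien-1-ol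
Conditions: i-Bu2AlH (2.5 equiv), CH2Cl2, −78 °C; aq. Rochelle salt
Reagents that add atoms: none
Why: 1,2-Reduction of a conjugated ester to the allylic alcohol with i-Bu2AlH; the alkenylstannane and the olefin geometries are not affected at −78 °C.

Step 13
Reactants: 23 (2E,4E)-2-{2-[(4aR,8aS)-2,5,5,8a-tetramethyl-3,4,4a,5,6,7,8,8a-octahydronaphthalen-1-yl]ethyl}-5-(tributylstannyl)penta-2,4-dien-1-ol; 24 4-bromofuran-2(5H)-one
Product: 25 4-[(1E,3E)-4-(hydroxymethyl)-6-[(4aR,8aS)-2,5,5,8a-tetramethyl-3,4,4a,5,6,7,8,8a-octahydronaphthalen-1-yl]hexa-1,3-dien-1-yl]furan-2(5H)-one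
Conditions: Pd2(dba)3 (5 mol%), AsPh3 (20 mol%), CuI (10 mol%), NMP, rt, dark
Reagents that add atoms: none
Why: Stille coupling of an alkenylstannane with a vinylogous acyl bromide forms C16–C17 with retention at both sp2 carbons; the neutral conditions should tolerate the free allylic alcohol and the base-sensitive butenolide.

## Compound list

1 | 2,4,4-trimethylcyclohex-2-en-1-one | CC1=CC(C)(C)CCC1=O | starting material
2 | (1S)-2,4,4-trimethylcyclohex-2-en-1-ol | CC1=CC(C)(C)CC[C@@H]1O | intermediate
3 | triethyl orthoacetate | CCOC(C)(OCC)OCC | starting material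
4 | 1-ethoxyethenyl (1S)-2,4,4-trimethylcyclohex-2-en-1-yl ether (ketene acetal) | CC1=CC(C)(C)CC[C@@H]1OC(=C)OCC | intermediate
5 | ethyl 2-[(1R)-2,6,6-trimethylcyclohex-2-en-1-yl]acetate | CC1=CCCC(C)(C)[C@H]1CC(=O)OCC | intermediate
6 | 2-[(1R)-2,6,6-trimethylcyclohex-2-en-1-yl]ethan-1-ol | CC1=CCCC(C)(C)[C@H]1CCO | intermediate
7 | (6R)-6-(2-bromoethyl)-1,5,5-trimethylcyclohex-1-ene | CC1=CCCC(C)(C)[C@H]1CCBr | intermediate
8 | pent-3-yn-1-ol | CC#CCCO | starting material
9 | {2-[(1R)-2,6,6-trimethylcyclohex-2-en-1-yl]ethyl}magnesium bromide | CC1=CCCC(C)(C)[C@H]1CC[Mg]Br | intermediate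
10 | bromomagnesium pent-3-yn-1-olate | CC#CCCO[Mg]Br | intermediate
11 | bromomagnesium (3Z)-3-(bromomagnesio)-4-methyl-6-[(1R)-2,6,6-trimethylcyclohex-2-en-1-yl]hex-3-en-1-olate | Br[Mg]OCC/C([Mg]Br)=C(\C)CC[C@H]1C(C)=CCCC1(C)C | intermediate
12 | (3Z)-3-iodo-4-methyl-6-[(1R)-2,6,6-trimethylcyclohex-2-en-1-yl]hex-3-en-1-ol | OCC/C(I)=C(\C)CC[C@H]1C(C)=CCCC1(C)C | intermediate
13 | 2-[(4aR,8aS)-2,5,5,8a-tetramethyl-3,4,4a,5,6,8a-hexahydronaphthalen-1-yl]ethan-1-ol | CC1=C(CCO)[C@@]2(C)C=CCC(C)(C)[C@H]2CC1 | intermediate
14 | 2-[(4aR,8aS)-2,5,5,8a-tetramethyl-3,4,4a,5,6,7,8,8a-octahydronaphthalen-1-yl]ethan-1-ol | CC1=C(CCO)[C@@]2(C)CCCC(C)(C)[C@H]2CC1 | intermediate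
15 | (4aR,8aS)-1-(2-iodoethyl)-2,5,5,8a-tetramethyl-3,4,4a,5,6,7,8,8a-octahydronaphthalene | CC1=C(CCI)[C@@]2(C)CCCC(C)(C)[C@H]2CC1 | intermediate
16 | triethyl phosphonoacetate | CCOC(=O)CP(=O)(OCC)OCC | starting material
17 | sodium salt of triethyl phosphonoacetate | [Na+].CCOC(=O)[CH-]P(=O)(OCC)OCC | intermediate
18 | ethyl 2-(diethoxyphosphoryl)-4-[(4aR,8aS)-2,5,5,8a-tetramethyl-3,4,4a,5,6,7,8,8a-octahydronaphthalen-1-yl]butanoate (epimers at C2) | CC1=C(CCC(C(=O)OCC)P(=O)(OCC)OCC)[C@@]2(C)CCCC(C)(C)[C@H]2CC1 | intermediate
19 | (2E)-3-(tributylstannyl)prop-2-en-1-ol | OC/C=C/[Sn](CCCC)(CCCC)CCCC | starting material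
20 | (2E)-3-(tributylstannyl)prop-2-enal | O=C/C=C/[Sn](CCCC)(CCCC)CCCC | intermediate
21 | sodium salt of 18 (phosphonate carbanion) | [Na+].CC1=C(CC[C-](C(=O)OCC)P(=O)(OCC)OCC)[C@@]2(C)CCCC(C)(C)[C@H]2CC1 | intermediate
22 | ethyl (2E,4E)-2-{2-[(4aR,8aS)-2,5,5,8a-tetramethyl-3,4,4a,5,6,7,8,8a-octahydronaphthalen-1-yl]ethyl}-5-(tributylstannyl)penta-2,4-dienoate | CC1=C(CC/C(=C\C=C\[Sn](CCCC)(CCCC)CCCC)C(=O)OCC)[C@@]2(C)CCCC(C)(C)[C@H]2CC1 | intermediate
23 | (2E,4E)-2-{2-[(4aR,8aS)-2,5,5,8a-tetramethyl-3,4,4a,5,6,7,8,8a-octahydronaphthalen-1-yl]ethyl}-5-(tributylstannyl)penta-2,4-dien-1-ol | CC1=C(CC/C(=C\C=C\[Sn](CCCC)(CCCC)CCCC)CO)[C@@]2(C)CCCC(C)(C)[C@H]2CC1 | intermediate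
24 | 4-bromofuran-2(5H)-one | BrC1=CC(=O)OC1 | starting material
25 | 4-[(1E,3E)-4-(hydroxymethyl)-6-[(4aR,8aS)-2,5,5,8a-tetramethyl-3,4,4a,5,6,7,8,8a-octahydronaphthalen-1-yl]hexa-1,3-dien-1-yl]furan-2(5H)-one | CC1=C(CC/C(=C\C=C\C2=CC(=O)OC2)CO)[C@@]2(C)CCCC(C)(C)[C@H]2CC1 | target

## Step count and least certain steps

Total step count: 13. Longest linear sequence: 12 steps (steps 1–9 and 11–13); step 10 prepares 20 separately.

**Step 6 (key step).** The most likely failure is slow migratory insertion of the hindered, tetrasubstituted alkenylpalladium into the unactivated trisubstituted ring olefin, so that protodepalladation or catalyst decay competes. The cause is the build-up of a quaternary centre between two fully substituted carbons. Fallback, from 12 back to 14: the alcohol is silylated (t-BuMe2SiCl, imidazole) to the silyl ether F1. Allylic oxidation of the ring-A methylene C2 (CrO3·3,5-dimethylpyrazole, CH2Cl2, −20 °C) gives the enone F2, in which C10 is the β-carbon of a polarised olefin. An intramolecular reductive Heck (conjugate-type) cyclisation (Pd(OAc)2, PPh3, HCO2Na, DMF, 80 °C) should then give the cis-fused ketone F3, the tether again allowing only the cis fusion. Huang-Minlon reduction (N2H4·H2O, KOH, diethylene glycol, 200 °C; fluoride treatment if any silyl ether survives) removes the C2 carbonyl and the silyl group and returns the route at 14, so that step 7 is not needed.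

**Step 5.** The most likely failure is β-hydride transfer from the alkyliron species (hydromagnesiation of the alkyne and loss of 9) or incomplete carbometalation, because 9 is a primary alkyl reagent with β-hydrogens used without large excess. Fallback, from 9 back to 12: 9 is treated with CuBr·SMe2 (THF, −40 °C) and added syn across ethyl but-2-ynoate at −78 °C. Iodine then gives the α-iodo enoate F4, whose geometry is fixed by the syn carbocupration. i-Bu2AlH gives the allylic alcohol F5; CBr4/PPh3 gives the allylic bromide F6; CuI-catalysed coupling with (i-PrO)Me2SiCH2MgCl gives the silane F7; Tamao oxidation (H2O2, KF, KHCO3) gives 12.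

**Step 2.** The most likely failure is a sluggish [3,3] shift at the neopentyl terminus C5, which leaves time for acid-promoted ionisation of the allylic ketene acetal (elimination, allylic scrambling, erosion of enantiopurity). Fallback, from 2 back to 6: acetylation (Ac2O, pyridine) gives the acetate F8. LiN(i-Pr)2 and Me3SiCl (THF, −78 °C) give the silyl ketene acetal F9, which should rearrange below 60 °C without acid (Ireland–Claisen) to give, after aqueous work-up, the acid F10. LiAlH4 reduces F10 directly to 6.

**Step 11.** The most likely failure is erosion of E-selectivity at C13=C14, because the α-alkyl group on the phosphonate lowers the preference for the anti oxaphosphetane. Fallback, from 15 back to 22: 15 is heated with ethyl (triphenylphosphoranylidene)acetate (MeCN, 80 °C) to give the phosphonium iodide F11. Aqueous NaOH gives the stabilised ylide F12, and a Wittig reaction of F12 with 20 (toluene, 90 °C), which is intrinsically more E-selective for trisubstituted enoates, gives 22.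

**Step 13.** The most likely failure is protodestannylation or homocoupling of the dienylstannane and oligomerisation of the dienyl butenolide if transmetalation is slow. Fallback, from 23 back to 25, with the polarity of the coupling reversed: iododestannylation (I2, CH2Cl2, 0 °C) gives the dienyl iodide F13. 24 is converted with (Bu3Sn)2 and Pd(PPh3)4 into the stannyl butenolide F14. Stille coupling of F13 with F14 (Pd2(dba)3, AsPh3, CuI, NMP, rt) gives 25.

## Further compounds

F1 | step 6 | tert-butyl{[(3Z)-3-iodo-4-methyl-6-[(1R)-2,6,6-trimethylcyclohex-2-en-1-yl]hex-3-en-1-yl]oxy}dimethylsilane | CC(C)(C)[Si](C)(C)OCC/C(I)=C(\C)CC[C@H]1C(C)=CCCC1(C)C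
F2 | step 6 | (4R)-4-[(3Z)-6-{[tert-butyl(dimethyl)silyl]oxy}-4-iodo-3-methylhex-3-en-1-yl]-3,5,5-trimethylcyclohex-2-en-1-one | CC(C)(C)[Si](C)(C)OCC/C(I)=C(\C)CC[C@H]1C(C)=CC(=O)CC1(C)C
F3 | step 6 | (4aR,8aS)-8-(2-{[tert-butyl(dimethyl)silyl]oxy}ethyl)-4,4,7,8a-tetramethyl-3,4,4a,5,6,8a-hexahydronaphthalen-2(1H)-one | CC1=C(CCO[Si](C)(C)C(C)(C)C)[C@@]2(C)CC(=O)CC(C)(C)[C@H]2CC1
F4 | step 5 | ethyl (2Z)-2-iodo-3-methyl-5-[(1R)-2,6,6-trimethylcyclohex-2-en-1-yl]pent-2-enoate | CCOC(=O)/C(I)=C(\C)CC[C@H]1C(C)=CCCC1(C)C
F5 | step 5 | (2Z)-2-iodo-3-methyl-5-[(1R)-2,6,6-trimethylcyclohex-2-en-1-yl]pent-2-en-1-ol | OC/C(I)=C(\C)CC[C@H]1C(C)=CCCC1(C)C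
F6 | step 5 | (6R)-6-[(3Z)-5-bromo-4-iodo-3-methylpent-3-en-1-yl]-1,5,5-trimethylcyclohex-1-ene | BrC/C(I)=C(\C)CC[C@H]1C(C)=CCCC1(C)C
F7 | step 5 | [(3Z)-3-iodo-4-methyl-6-[(1R)-2,6,6-trimethylcyclohex-2-en-1-yl]hex-3-en-1-yl](dimethyl)(propan-2-yloxy)silane | CC(C)O[Si](C)(C)CC/C(I)=C(\C)CC[C@H]1C(C)=CCCC1(C)C
F8 | step 2 | (1S)-2,4,4-trimethylcyclohex-2-en-1-yl acetate | CC(=O)O[C@H]1CCC(C)(C)C=C1C
F9 | step 2 | trimethyl[(1-{[(1S)-2,4,4-trimethylcyclohex-2-en-1-yl]oxy}ethenyl)oxy]silane | C=C(O[Si](C)(C)C)O[C@H]1CCC(C)(C)C=C1C
F10 | step 2 | 2-[(1R)-2,6,6-trimethylcyclohex-2-en-1-yl]acetic acid | CC1=CCCC(C)(C)[C@H]1CC(=O)O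
F11 | step 11 | {1-ethoxy-1-oxo-4-[(4aR,8aS)-2,5,5,8a-tetramethyl-3,4,4a,5,6,7,8,8a-octahydronaphthalen-1-yl]butan-2-yl}triphenylphosphonium iodide | [I-].CC1=C(CCC(C(=O)OCC)[P+](c3ccccc3)(c4ccccc4)c5ccccc5)[C@@]2(C)CCCC(C)(C)[C@H]2CC1
F12 | step 11 | ethyl 4-[(4aR,8aS)-2,5,5,8a-tetramethyl-3,4,4a,5,6,7,8,8a-octahydronaphthalen-1-yl]-2-(triphenylphosphoranylidene)butanoate | CC1=C(CCC(C(=O)OCC)=P(c3ccccc3)(c4ccccc4)c5ccccc5)[C@@]2(C)CCCC(C)(C)[C@H]2CC1
F13 | step 13 | (2E,4E)-5-iodo-2-{2-[(4aR,8aS)-2,5,5,8a-tetramethyl-3,4,4a,5,6,7,8,8a-octahydronaphthalen-1-yl]ethyl}penta-2,4-dien-1-ol | CC1=C(CC/C(=C\C=C\I)CO)[C@@]2(C)CCCC(C)(C)[C@H]2CC1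
F14 | step 13 | 4-(tributylstannyl)furan-2(5H)-one | O=C1C=C([Sn](CCCC)(CCCC)CCCC)CO1
A1 | alternative 1 | (8aS)-8a-methyl-3,4,8,8a-tetrahydronaphthalene-1,6(2H,7H)-dione (Wieland–Miescher ketone) | O=C1CCCC2=CC(=O)CC[C@]12C
A2 | alternative 1 | (8aS)-5,5,8a-trimethyl-3,5,6,7,8,8a-hexahydronaphthalen-1(2H)-one | O=C1CCC=C2C(C)(C)CCC[C@]12C
A3 | alternative 2 | methyl (6Z)-7,11-dimethyl-3-oxododeca-6,10-dienoate | COC(=O)CC(=O)CC/C=C(/C)CCC=C(C)C
A4 | alternative 2 | methyl (4aR,8aS)-5,5,8a-trimethyl-2-oxodecahydronaphthalene-1-carboxylate (epimers at C1) | COC(=O)C1C(=O)CC[C@@H]2C(C)(C)CCC[C@]12C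
A5 | alternative 3 | (3E)-4,8,8-trimethyl-3-(prop-1-en-2-yl)deca-3,9-dien-1-ol | C=C(C)/C(CCO)=C(\C)CCCC(C)(C)C=C
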